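**Assumptions (one line each)**
- Scopoletin (6-methoxy-7-hydroxycoumarin) and 4-methoxyresorcinol are taken as commercial.
- The target is a 3,8'-bicoumarin, C20H14O8, with no stereocentres. The biaryl axis is not configurationally defined in the SMILES, so no axial control is attempted.

## Retrosynthetic overview
1. Target ⇒ 7-O-benzyl ether (one deprotection). That ⇒ the 4-SMe bicoumarin (traceless reductive removal of SMe).
2. Key disconnection is the C3–C8' biaryl bond. A sulfonium-[3,3] C–H/C–H coupling joins scopoletin (its only free ortho position is C8') to a 4-(methylsulfinyl)coumarin, whose S on C4 delivers the bond to C3.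
3. The sulfoxide comes from 4-hydroxycoumarin (tosylate, then MeS⁻, then oxidation). The 4-hydroxycoumarin lactone comes from a 2-hydroxyacetophenone and diethyl carbonate, and that acetophenone from 4-methoxyresorcinol.
4. Ring order: scopoletin (ring B) is bought. Ring A's lactone is built first, then the biaryl bond, then the C4 traceless group and the benzyl group are removed.

## Route

**Step 1**
Reactants: 1 (4-methoxyresorcinol), 2 (acetic acid)
Product: 3 (2,4-dihydroxy-5-methoxyacetophenone)
Conditions: AcOH, BF3·OEt2, 90 °C
Reagents that add atoms: acetic acid, CC(=O)O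
Why: Friedel–Crafts (Hoesch-type) acylation goes at C6, which is ortho to one OH and para to the other.

**Step 2**
Reactants: 3, 4 (benzyl bromide)
Product: 5 (4-benzyloxy-2-hydroxy-5-methoxyacetophenone)
Conditions: BnBr, KHCO3, KI, MeCN, 80 °C
Reagents that add atoms: benzyl bromide, BrCc1ccccc1
Why: Williamson etherification is selective for the 4-OH, because the 2-OH is locked in a hydrogen bond to the ketone.

**Step 3**
Reactants: 5, 6 (diethyl carbonate)
Product: 7 (7-benzyloxy-4-hydroxy-6-methoxycoumarin)
Conditions: NaH (4 equiv), (EtO)2CO, toluene, reflux; then aqueous HCl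
Reagents that add atoms: diethyl carbonate, CCOC(=O)OCC
Why: Claisen-type carbethoxylation of the methyl ketone gives a β-ketoester, and phenoxide lactonisation closes the 4-hydroxycoumarin ring (ring A).

**Step 4**
Reactants: 7, 8 (TsCl)
Product: 9 (4-tosyloxy-7-benzyloxy-6-methoxycoumarin)
Conditions: TsCl, Et3N, CH2Cl2, 0 °C to rt
Reagents that add atoms: p-toluenesulfonyl chloride, Cc1ccc(S(=O)(=O)Cl)cc1
Why: the vinylogous acid O–H is sulfonylated, which makes C4 an excellent electrophile for the next step.

**Step 5**
Reactants: 9, 10 (sodium thiomethoxide)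
Product: 11 (7-benzyloxy-6-methoxy-4-(methylthio)coumarin)
Conditions: NaSMe (1.05 equiv), DMF, 0 °C
Reagents that add atoms: sodium thiomethoxide, C[S-].[Na+]
Why: vinylogous SNAr (addition–elimination) at C4 displaces tosylate.

**Step 6**
Reactants: 11, 12 (mCPBA)
Product: 13 (7-benzyloxy-6-methoxy-4-(methylsulfinyl)coumarin, racemic at S)
Conditions: mCPBA (1.0 equiv), CH2Cl2, –20 °C
Reagents that add atoms: mCPBA, OOC(=O)c1cccc(Cl)c1
Why: chemoselective S-oxidation; the electron-poor coumarin C=C and the benzyl ether are untouched.

**Step 7 (key new step)**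
Reactants: 13, 14 (scopoletin)
Product: 15 (7-benzyloxy-6-methoxy-4-(methylthio)-3-(7'-hydroxy-6'-methoxycoumarin-8'-yl)coumarin)
Conditions: 13, Tf2O (1.1 equiv), CH2Cl2, –78 °C, 10 min; then 14 (1.5 equiv) and 2,6-di-tert-butyl-4-methylpyridine (DTBMP, 2 equiv), MeCN/CH2Cl2, –78 °C to 25 °C
Reagents that add atoms: none (Tf2O, DTBMP and the sulfoxide oxygen leave as TfOH/triflate salts and water-level by-products)
Why: Proposed new method: Tf2O activates the sulfoxide to an S–OTf sulfonium, scopoletin's 7'-OH attacks S, and the resulting aryloxysulfonium undergoes a [3,3] shift across O–S–C4=C3 and C7'=C8'. This forms the C3–C8' bond regiospecifically, because C8' is the only free ortho carbon of the phenol and C3 is the carbon ortho to S on the coumarin. Tautomerisation then rearomatises ring B and regenerates the C3=C4 alkene with SMe retained at C4. The closest known reaction is the interrupted-Pummerer sulfonium-[3,3] C–H/C–H coupling of phenols with aryl sulfoxides, here extended to an electron-poor 4-sulfinyl coumarin (a β-sulfinyl acrylate) as the α-arylating partner. No stereocentre is formed.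

**Step 8**
Reactants: 15
Product: 16 (7-benzyloxy-6,6'-dimethoxy-7'-hydroxy-3,8'-bicoumarin)
Conditions: Pd2(dba)3 (5 mol%), tri(2-furyl)phosphine (20 mol%), CuTC (2.5 equiv), Et3SiH (3 equiv), THF, 50 °C
Reagents that add atoms: none (Et3SiH supplies only H)
Why: Liebeskind–Srogl-type Pd/Cu-mediated hydrodesulfurisation of a heteroaryl thioether removes the traceless directing SMe; the lactones, OMe, OBn and free phenol survive.

**Step 9**
Reactants: 16
Product: 17 (target, Ipomopsin)
Conditions: BCl3 (3 equiv), pentamethylbenzene (3 equiv), CH2Cl2, –78 °C, 30 min; quench MeOH/NaHCO3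
Reagents that add atoms: none
Why: BCl3 cleaves the aryl benzyl ether at –78 °C, with pentamethylbenzene trapping the benzyl cation, and leaves the aryl methyl ethers and lactones intact.

## Compound list
1 | 4-methoxyresorcinol | COc1ccc(O)cc1O | starting material
2 | acetic acid | CC(=O)O | starting material
3 | 2,4-dihydroxy-5-methoxyacetophenone | CC(=O)c1cc(OC)c(O)cc1O | intermediate
4 | benzyl bromide | BrCc1ccccc1 | starting material
5 | 4-benzyloxy-2-hydroxy-5-methoxyacetophenone | CC(=O)c1cc(OC)c(OCc2ccccc2)cc1O | intermediate
6 | diethyl carbonate | CCOC(=O)OCC | starting material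
7 | 7-benzyloxy-4-hydroxy-6-methoxycoumarin | COc1cc2c(O)cc(=O)oc2cc1OCc1ccccc1 | intermediate
8 | p-toluenesulfonyl chloride | Cc1ccc(S(=O)(=O)Cl)cc1 | starting material
9 | 7-benzyloxy-6-methoxy-4-tosyloxycoumarin | COc1cc2c(OS(=O)(=O)c3ccc(C)cc3)cc(=O)oc2cc1OCc1ccccc1 | intermediate
10 | sodium thiomethoxide | C[S-].[Na+] | starting material
11 | 7-benzyloxy-6-methoxy-4-(methylthio)coumarin | COc1cc2c(SC)cc(=O)oc2cc1OCc1ccccc1 | intermediate
12 | mCPBA | OOC(=O)c1cccc(Cl)c1 | starting material
13 | 7-benzyloxy-6-methoxy-4-(methylsulfinyl)coumarin | COc1cc2c(S(C)=O)cc(=O)oc2cc1OCc1ccccc1 | intermediate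
14 | scopoletin (7-hydroxy-6-methoxycoumarin) | COc1cc2ccc(=O)oc2cc1O | starting material
15 | 4-SMe, 7-OBn 3,8'-bicoumarin | COc1cc2c(SC)c(-c3c(O)c(OC)cc4ccc(=O)oc34)c(=O)oc2cc1OCc1ccccc1 | intermediate
16 | 7-O-benzyl-Ipomopsin | COc1cc2cc(-c3c(O)c(OC)cc4ccc(=O)oc34)c(=O)oc2cc1OCc1ccccc1 | intermediate
17 | Ipomopsin (7,7'-dihydroxy-6,6'-dimethoxy-3,8'-bicoumarin) | COc1cc2cc(-c3c(O)c(OC)cc4ccc(=O)oc34)c(=O)oc2cc1O | target

## Totals
- Total steps: 9.
- Longest linear sequence: 9 steps (4-methoxyresorcinol to 17); scopoletin is purchased.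

## Three steps most likely to fail
1. **Step 7 (new sulfonium-[3,3] coupling).** Failure modes are Pummerer decomposition of the S-methyl sulfoxide, attack of phenol O at the very electrophilic C4, and acid-mediated loss of the benzyl group.
   - Fallback (known chemistry): a Suzuki route to 16. Make 3-bromo-7-benzyloxy-6-methoxycoumarin by Knoevenagel condensation of the corresponding salicylaldehyde with Meldrum's acid, then NBS decarboxylative bromination. Borylate scopoletin at C8 by hydrosilyl-directed Ir-catalysed ortho C–H borylation. Couple the two with Pd(dppf)Cl2 and K3PO4, then finish with step 9.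
2. **Step 8 (Pd/Cu hydrodesulfurisation of the hindered 4-SMe).**
   - Fallback: reduce 15 by conjugate hydride addition (L-Selectride or NaBH4) to the 4-SMe-3,4-dihydrocoumarin, which may eliminate MeS⁻ directly. Otherwise oxidise with mCPBA and effect sulfoxide syn-elimination on heating, restoring C3=C4 with H at C4.
3. **Step 6 (selective S-oxidation of the electrophilic 4-thiocoumarin).** Over-oxidation to the sulfone or hydrolysis of the 4-sulfinyl group are the risks.
   - Fallback: skip the isolated sulfoxide. Treat sulfide 11 with NCS to form the chlorosulfonium in situ, add scopoletin, and let the aryloxysulfonium undergo the same [3,3] shift.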